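**Retrosynthetic overview**

1. The route rests on the C6 carbinol (the lactone oxygen), which is allylic to the trans, trisubstituted C4=C5 alkene bearing the C15 methyl inside the ten-membered carbocycle C1–C10 (germacrane numbering; C14 is the CH2OH carbon on C10, the γ-lactone C12–O–C6 is fused at C6/C7).
2. Key disconnection: C5–C6 and C4–C15 are formed together by nickel-catalysed union of a terminal alkyne (C4≡C5), the C6 aldehyde and one methyl of Me2Zn; this closes the ten-membered ring first.
3. The γ-lactone (O6–C12) is the second ring, closed after the macrocycle; C13 methylenation, C2 acetate, C8 methacrylate and PMB removal follow.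
4. The acyclic ynal is built from vinyl iodide 5 (C14, C10, C1, C2; from but-2-yne-1,4-diol) and epoxide 12 (C6–C9, C11, C12; from dimethyl (S)-malate and tert-butyl bromoacetate), joined at C9–C10; C3–C5 are added to the C2 enal by catalytic asymmetric propargylation.

Key step: step 15

Remarks on the chemistry (assumptions, one line each):
- Germacrane numbering is used for all intermediates.
- The C11–C12 arm on C7 and the oxygen on C8 are anti along C6–C9 (a syn-aldol would give the wrong pair), so the pair is set by anti-selective alkylation of a malate dianion; this also avoids a β,γ-unsaturated C8 aldehyde.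
- The tert-butyl ester is not cleaved with strong protic acid, which would also remove the TES and PMB ethers and endanger the 1(10),4-diene; it is dealkylated with TMSOTf/2,6-lutidine.
- The THP acetal carbon (5, 13–16) and C11 of 30 and 31 are inconsequential epimer mixtures.
- In step 11 the (S)-enantiomer of the phosphoric acid is assumed to direct Si-face attack, by analogy with its known face selectivity for aryl and α,β-unsaturated aldehydes.

**Fragment A (vinyl iodide)**

Step 1
Reactants: 1 but-2-yne-1,4-diol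
Product: 2 4-[(4-methoxybenzyl)oxy]but-2-yn-1-ol
Conditions: NaH (1.0 equiv), 4-methoxybenzyl chloride (1.0 equiv), n-Bu4NI (cat.), THF/DMF, 0 °C → rt; 1 in threefold excess
Reagents that add atoms: 4-methoxybenzyl chloride, COc1ccc(CCl)cc1
Why: Williamson etherification of the monosodium alkoxide; the excess of the symmetrical diol keeps bis-ether formation low.

Step 2
Reactants: 2 4-[(4-methoxybenzyl)oxy]but-2-yn-1-ol
Product: 4 (2Z)-3-iodo-4-[(4-methoxybenzyl)oxy]but-2-en-1-ol, via cyclic alkenylaluminate 3 (not isolated)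
Conditions: NaAlH2(OCH2CH2OMe)2, THF, 0 °C → rt; EtOAc; then I2, THF, −78 → 0 °C
Reagents that add atoms: iodine, II
Why: Hydroxyl-directed trans-hydroalumination puts hydride on C1 and aluminium on C10 in a five-membered alanate, and iodinolysis with retention gives the iodide cis to the C2 carbon, which fixes the later cis C1=C10 geometry.

Step 3
Reactants: 4 (2Z)-3-iodo-4-[(4-methoxybenzyl)oxy]but-2-en-1-ol
Product: 5 2-({(2Z)-3-iodo-4-[(4-methoxybenzyl)oxy]but-2-en-1-yl}oxy)oxane (THP ether)
Conditions: 3,4-dihydro-2H-pyran, PPTS (cat.), CH2Cl2, rt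
Reagents that add atoms: 3,4-dihydro-2H-pyran, C1=COCCC1
Why: Acid-catalysed acetalisation of the primary alcohol; the acetal tolerates t-BuLi and, unlike a silyl ether cis to the alkenyllithium, cannot migrate from oxygen to carbon.

**Fragment B (epoxide)**

Step 4
Reactants: 6 dimethyl (S)-malate; 7 tert-butyl bromoacetate
Product: 9 1-tert-butyl 2,3-dimethyl (2R,3S)-3-hydroxypropane-1,2,3-tricarboxylate, via dilithium alkoxide enolate 8 (not isolated)
Conditions: LiN(iPr)2 (2.1 equiv), THF, −78 → −20 °C; then 7, −78 → −10 °C; AcOH, −78 °C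
Reagents that add atoms: tert-butyl bromoacetate (7), BrCC(=O)OC(C)(C)C
Why: Fráter–Seebach alkylation, in which the chelated alkoxide enolate is alkylated anti to the carbinol substituent so that C7 is set anti to the C8 oxygen (C8 comes from the malate), while the cold acidic quench and the bulky ester keep the alkoxide from lactonising.

Step 5
Reactants: 9 1-tert-butyl 2,3-dimethyl (2R,3S)-3-hydroxypropane-1,2,3-tricarboxylate
Product: 10 4-tert-butyl 1-methyl (2R)-2-[(1S)-1,2-dihydroxyethyl]butanedioate
Conditions: BH3·SMe2 (1.05 equiv), NaBH4 (5 mol%), THF, 0 °C → rt; MeOH quench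
Reagents that add atoms: none
Why: Hydroxyl-directed borane reduction, in which the C8 alkoxyborane delivers hydride through a five-membered chelate to the adjacent α-hydroxy ester only and leaves the C6 methyl and C12 tert-butyl esters.

Step 6
Reactants: 10 4-tert-butyl 1-methyl (2R)-2-[(1S)-1,2-dihydroxyethyl]butanedioate
Product: 12 4-tert-butyl 1-methyl (2R)-2-[(2S)-oxiran-2-yl]butanedioate, via primary monotosylate 11 (not isolated)
Conditions: TsCl (1.05 equiv), Bu2SnO (2 mol%), Et3N, CH2Cl2, 0 °C; then K2CO3, MeOH, 0 °C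
Reagents that add atoms: none
Why: Tin-acetal-catalysed sulfonylation is selective for the primary hydroxyl, and intramolecular Williamson closure (3-exo-tet) by the C8 alkoxide gives the terminal epoxide without touching C8.

**Union and elaboration to the ynal**

Step 7
Reactants: 5 THP-protected vinyl iodide; 12 4-tert-butyl 1-methyl (2R)-2-[(2S)-oxiran-2-yl]butanedioate
Product: 15 4-tert-butyl 1-methyl (2R)-2-[(1R,3E)-1-hydroxy-3-{[(4-methoxybenzyl)oxy]methyl}-5-(oxan-2-yloxy)pent-3-en-1-yl]butanedioate (C9 and C2 cis on C1=C10), via alkenyllithium 13 (not isolated), via alkenylmagnesium bromide 14 (not isolated)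
Conditions: 5 (1.3 equiv), t-BuLi (2.6 equiv), Et2O, −78 °C; MgBr2·OEt2, −78 → −40 °C; then CuI (15 mol%), 12, THF, −40 → −20 °C; aq. NH4Cl
Reagents that add atoms: none
Why: Iodine–lithium exchange and transmetalation keep the alkene geometry, and copper-catalysed SN2 opening of the terminal epoxide at the unhindered C9 methylene forms C9–C10 at low temperature faster than the Grignard reagent attacks the esters.

Step 8
Reactants: 15 C8 alcohol
Product: 16 4-tert-butyl 1-methyl (2R)-2-[(1R,3E)-1-(tert-butyldimethylsilyloxy)-3-{[(4-methoxybenzyl)oxy]methyl}-5-(oxan-2-yloxy)pent-3-en-1-yl]butanedioate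
Conditions: TBSCl, imidazole, DMAP (cat.), DMF, rt
Reagents that add atoms: tert-butyldimethylsilyl chloride, CC(C)(C)[Si](C)(C)Cl
Why: Silylation of the secondary alcohol, which must precede release of the C2 aldehyde because a free C8 hydroxyl would add to the cis-disposed aldehyde to give a six-membered lactol.

Step 9
Reactants: 16 C8 TBS ether with C2 THP ether
Product: 17 4-tert-butyl 1-methyl (2R)-2-[(1R,3E)-1-(tert-butyldimethylsilyloxy)-5-hydroxy-3-{[(4-methoxybenzyl)oxy]methyl}pent-3-en-1-yl]butanedioate
Conditions: PPTS (cat.), MeOH, rt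
Reagents that add atoms: none
Why: Acid-catalysed transacetalisation to methanol removes the THP group, while the secondary TBS ether, the PMB ether and both esters stay.

Step 10
Reactants: 17 C2 allylic alcohol
Product: 18 4-tert-butyl 1-methyl (2R)-2-[(1R,3E)-1-(tert-butyldimethylsilyloxy)-3-{[(4-methoxybenzyl)oxy]methyl}-5-oxopent-3-en-1-yl]butanedioate (C2 enal)
Conditions: MnO2 (excess), CH2Cl2, rt
Reagents that add atoms: none
Why: MnO2 oxidises the allylic alcohol chemoselectively to the enal under neutral conditions that should not isomerise the trisubstituted alkene.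

Step 11
Reactants: 18 C2 enal; 19 allenylboronic acid pinacol ester
Product: 20 4-tert-butyl 1-methyl (2R)-2-[(1R,3E,5S)-1-(tert-butyldimethylsilyloxy)-5-hydroxy-3-{[(4-methoxybenzyl)oxy]methyl}oct-3-en-7-yn-1-yl]butanedioate
Conditions: 19 (1.5 equiv), (S)-TRIP [(S)-3,3′-bis(2,4,6-triisopropylphenyl)-1,1′-binaphthyl-2,2′-diyl hydrogen phosphate, 10 mol%], 4 Å molecular sieves, toluene, −20 → 0 °C
Reagents that add atoms: allenylboronic acid pinacol ester (19), C=C=CB1OC(C)(C)C(C)(C)O1
Why: Chiral phosphoric acid-catalysed propargylation, in which the allenylboronate adds through a closed six-membered transition state (SE2′) and the catalyst, hydrogen-bonded to a boronate oxygen and the formyl hydrogen, selects the Si face of the aldehyde to set C2 as S.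

Step 12
Reactants: 20 C2 homopropargylic alcohol
Product: 21 4-tert-butyl 1-methyl (2R)-2-[(1R,3E,5S)-1-(tert-butyldimethylsilyloxy)-3-{[(4-methoxybenzyl)oxy]methyl}-5-(triethylsilyloxy)oct-3-en-7-yn-1-yl]butanedioate
Conditions: TESCl, imidazole, CH2Cl2, 0 °C
Reagents that add atoms: triethylsilyl chloride, CC[Si](Cl)(CC)CC
Why: Silylation of the only free hydroxyl gives an allylic ether that, unlike an ester, is inert to zerovalent nickel and can later be removed before the TBS group.

Step 13
Reactants: 21 C6 methyl ester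
Product: 22 tert-butyl (3S,4R,6E,8S)-4-(tert-butyldimethylsilyloxy)-3-(hydroxymethyl)-6-{[(4-methoxybenzyl)oxy]methyl}-8-(triethylsilyloxy)undec-6-en-10-ynoate
Conditions: LiBH4, MeOH (1 equiv), Et2O, 0 °C → rt
Reagents that add atoms: none
Why: LiBH4 reduces the methyl ester but not the hindered tert-butyl ester, so C6 and C12 are told apart.

Step 14
Reactants: 22 C6 primary alcohol
Product: 23 tert-butyl (3R,4R,6E,8S)-4-(tert-butyldimethylsilyloxy)-3-formyl-6-{[(4-methoxybenzyl)oxy]methyl}-8-(triethylsilyloxy)undec-6-en-10-ynoate (the ynal)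
Conditions: Dess–Martin periodinane, CH2Cl2, 0 °C → rt; used at once
Reagents that add atoms: none
Why: Dess–Martin oxidation under non-basic conditions should give the α-branched aldehyde without epimerising C7 or eliminating the β-silyloxy group.

**Key step and end game**

Step 15
Reactants: 23 ynal; 24 dimethylzinc
Product: 25 macrocyclic dienol: cyclodeca-1(10),4-diene with C6 hydroxyl (R), C7 CH2CO2tBu (S), C8 OTBS (R), C2 OTES (S), C4 methyl and C10 CH2OPMB; C4=C5 trans and C1=C10 cis in the ring
Conditions: Ni(cod)2 (20 mol%), IMes·HCl (20 mol%), KOtBu (20 mol%), Me2Zn (3 equiv), toluene/THF, 23 added by syringe pump over 8 h to 2 mM, 0 °C → rt; aq. NH4Cl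
Reagents that add atoms: dimethylzinc (24), C[Zn]C
Why: Proposed new method: zerovalent nickel is expected to bind the terminal alkyne and the C6 aldehyde of 23 and couple them oxidatively to an oxanickelacyclopentene in which C5–C6 is formed and nickel sits on C4; methyl transfer from Me2Zn to nickel, with zinc taking the alkoxide, and C–C reductive elimination then place C15 on C4 cis to C6, which makes C4=C5 trans within the ring. The closest known reactions are the nickel-catalysed alkylative cyclisations of ynals with organozincs to five- and six-membered rings, the three-component coupling of aldehydes, terminal alkynes and organozincs, and the endo-selective reductive macrocyclisation of ynals with silanes. The ten-membered carbocycle is closed in the endo mode (10-endo-dig at C5), so that both alkyne carbons become ring members. The new C6 centre is controlled by the C7 stereocentre: Felkin–Anh attack anti to the C8 branch and 1,3-anti induction from the C8 silyloxy group reinforce each other in this C7/C8-anti aldehyde and both lead to the 6R, 6,7-trans carbinol. The step needs endo regiochemistry and ring closure in preference to oligomerisation; the unsubstituted alkyne terminus together with the small carbene ligand IMes directs C–C bond formation to C5, and the preformed cis C1=C10 alkene folds the chain so that, under slow addition at high dilution, C5 and C6 can meet. Me2Zn has no β-hydrogen, so transfer of hydride in place of methyl is excluded.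

Step 16
Reactants: 25 macrocyclic dienol tert-butyl ester
Product: 27 hydroxy acid: as 25 with C12 as free carboxylic acid (C6 OH, C8 OTBS, C2 OTES, C14 OPMB), via bis(trimethylsilyl) derivative 26 (not isolated)
Conditions: TMSOTf (4 equiv), 2,6-lutidine (6 equiv), CH2Cl2, 0 °C → rt; then MeOH, 0 °C; pH 5 buffer
Reagents that add atoms: none
Why: Silyl triflate-mediated dealkylation of the tert-butyl ester (loss of 2-methylpropene from the O-silylated ester) avoids protic acid, and brief methanolysis then frees the acid and the C6 hydroxyl while the TES, TBS and PMB ethers stay.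

Step 17
Reactants: 27 hydroxy acid
Product: 28 trans-fused γ-lactone (12,6-olide): (2S,6R,7S,8R)-8-OTBS, 2-OTES, 14-OPMB germacra-1(10),4-dien-12,6-olide
Conditions: EDC·HCl, DMAP, CH2Cl2, 0 °C → rt
Reagents that add atoms: none
Why: Carbodiimide activation (Steglich lactonisation) closes the five-membered lactone on the only free hydroxyl, O6, and the 6,7-trans ring fusion follows from the C6 and C7 configurations already set.

Step 18
Reactants: 28 γ-lactone
Product: 30 C11 dimethylaminomethyl lactone (Mannich base, C11 epimers), via lithium lactone enolate 29 (not isolated)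
Conditions: LiN(iPr)2 (1.1 equiv), THF, −78 °C; then CH2=NMe2+ I− (Eschenmoser's salt), −78 → 0 °C
Reagents that add atoms: N,N-dimethylmethyleneiminium iodide, C=[N+](C)C.[I-]
Why: Mannich reaction of the lactone lithium enolate with the preformed iminium salt, the lactone α-CH2 being the only acidic site and the new C11 centre being removed in the next step.

Step 19
Reactants: 30 Mannich base
Product: 32 α-methylene lactone: (2S,6R,7S,8R)-8-OTBS, 2-OTES, 14-OPMB germacra-1(10),4,11(13)-trien-12,6-olide, via trimethylammonium iodide 31 (not isolated)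
Conditions: MeI, MeOH/CH2Cl2, rt; then aq. NaHCO3, EtOAc, rt
Reagents that add atoms: none
Why: Exhaustive N-methylation followed by base-induced β-elimination of trimethylamine gives the exocyclic C11=C13 alkene.

Step 20
Reactants: 32 α-methylene lactone with C2 OTES
Product: 33 C2 alcohol (8-OTBS, 14-OPMB)
Conditions: HF·pyridine, pyridine, THF, 0 °C
Reagents that add atoms: none
Why: Buffered HF·pyridine cleaves the less hindered triethylsilyl ether much faster than the tert-butyldimethylsilyl ether.

Step 21
Reactants: 33 C2 alcohol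
Product: 34 C2 acetate (8-OTBS, 14-OPMB)
Conditions: Ac2O, pyridine, DMAP (cat.), CH2Cl2, 0 °C → rt
Reagents that add atoms: acetic anhydride, CC(=O)OC(C)=O
Why: DMAP-catalysed acetylation of the only free hydroxyl.

Step 22
Reactants: 34 C2 acetate with C8 OTBS
Product: 35 C8 alcohol (2-OAc, 14-OPMB)
Conditions: HF·pyridine (excess), THF, 0 °C → rt
Reagents that add atoms: none
Why: Fluoride-mediated desilylation under acidic, non-basic conditions leaves the acetate, PMB ether and α-methylene lactone intact and avoids base-induced translactonisation to O8.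

Step 23
Reactants: 35 C8 alcohol
Product: 36 C8 methacrylate (2-OAc, 14-OPMB)
Conditions: methacrylic anhydride, Et3N, DMAP, CH2Cl2, 0 °C → rt
Reagents that add atoms: methacrylic anhydride, CC(=C)C(=O)OC(=O)C(C)=C
Why: DMAP-catalysed acylation with the anhydride esterifies the hindered secondary C8 alcohol.

Step 24
Reactants: 36 PMB-protected target
Product: 37 CNP0138477.2, (2S,6R,7R,8R)-2-acetoxy-14-hydroxy-8-(methacryloyloxy)germacra-1(10),4,11(13)-trien-12,6-olide (C1=C10 cis and C4=C5 trans in the ring)
Conditions: DDQ, CH2Cl2/pH 7 buffer, 0 °C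
Reagents that add atoms: none
Why: DDQ oxidises the PMB ether to a benzylic oxocarbenium ion that the buffer hydrolyses, while esters, lactone and the isolated alkenes are inert at 0 °C.

**Compound list**

1 | but-2-yne-1,4-diol | OCC#CCO | starting material
2 | 4-[(4-methoxybenzyl)oxy]but-2-yn-1-ol | OCC#CCOCc1ccc(OC)cc1 | intermediate
3 | sodium cyclic alkenylaluminate (2,5-dihydro-1,2-oxaaluminole, Al on O2 and C10) | [Na+].COCCO[Al-]1(OCCOC)OCC=C1COCc1ccc(OC)cc1 | intermediate
4 | (2Z)-3-iodo-4-[(4-methoxybenzyl)oxy]but-2-en-1-ol | OC/C=C(\I)COCc1ccc(OC)cc1 | intermediate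
5 | 2-({(2Z)-3-iodo-4-[(4-methoxybenzyl)oxy]but-2-en-1-yl}oxy)oxane | I/C(COCc1ccc(OC)cc1)=C\COC1CCCCO1 | intermediate
6 | dimethyl (S)-malate | COC(=O)C[C@H](O)C(=O)OC | starting material
7 | tert-butyl bromoacetate | BrCC(=O)OC(C)(C)C | starting material
8 | dilithium alkoxide enolate of 6 | [Li+].[Li+].COC(=O)[C@@H]([O-])C=C([O-])OC | intermediate
9 | 1-tert-butyl 2,3-dimethyl (2R,3S)-3-hydroxypropane-1,2,3-tricarboxylate | COC(=O)[C@H](CC(=O)OC(C)(C)C)[C@H](O)C(=O)OC | intermediate
10 | 4-tert-butyl 1-methyl (2R)-2-[(1S)-1,2-dihydroxyethyl]butanedioate | COC(=O)[C@H](CC(=O)OC(C)(C)C)[C@H](O)CO | intermediate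
11 | primary monotosylate of 10 | COC(=O)[C@H](CC(=O)OC(C)(C)C)[C@H](O)COS(=O)(=O)c1ccc(C)cc1 | intermediate
12 | 4-tert-butyl 1-methyl (2R)-2-[(2S)-oxiran-2-yl]butanedioate | COC(=O)[C@H](CC(=O)OC(C)(C)C)[C@H]1CO1 | intermediate
13 | alkenyllithium from 5 | [Li]/C(COCc1ccc(OC)cc1)=C\COC1CCCCO1 | intermediate
14 | alkenylmagnesium bromide from 5 | Br[Mg]/C(COCc1ccc(OC)cc1)=C\COC1CCCCO1 | intermediate
15 | coupled C8 alcohol (C6 methyl ester, C12 tert-butyl ester, C14 OPMB, C2 OTHP) | COC(=O)[C@H](CC(=O)OC(C)(C)C)[C@H](O)C/C(COCc1ccc(OC)cc1)=C\COC1CCCCO1 | intermediate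
16 | C8 TBS ether of 15 | COC(=O)[C@H](CC(=O)OC(C)(C)C)[C@H](O[Si](C)(C)C(C)(C)C)C/C(COCc1ccc(OC)cc1)=C\COC1CCCCO1 | intermediate
17 | C2 allylic alcohol | COC(=O)[C@H](CC(=O)OC(C)(C)C)[C@H](O[Si](C)(C)C(C)(C)C)C/C(COCc1ccc(OC)cc1)=C\CO | intermediate
18 | C2 enal | COC(=O)[C@H](CC(=O)OC(C)(C)C)[C@H](O[Si](C)(C)C(C)(C)C)C/C(COCc1ccc(OC)cc1)=C\C=O | intermediate
19 | allenylboronic acid pinacol ester | C=C=CB1OC(C)(C)C(C)(C)O1 | starting material
20 | (2S)-homopropargylic alcohol | COC(=O)[C@H](CC(=O)OC(C)(C)C)[C@H](O[Si](C)(C)C(C)(C)C)C/C(COCc1ccc(OC)cc1)=C\[C@@H](O)CC#C | intermediate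
21 | C2 TES ether of 20 | COC(=O)[C@H](CC(=O)OC(C)(C)C)[C@H](O[Si](C)(C)C(C)(C)C)C/C(COCc1ccc(OC)cc1)=C\[C@@H](O[Si](CC)(CC)CC)CC#C | intermediate
22 | C6 primary alcohol | OC[C@H](CC(=O)OC(C)(C)C)[C@H](O[Si](C)(C)C(C)(C)C)C/C(COCc1ccc(OC)cc1)=C\[C@@H](O[Si](CC)(CC)CC)CC#C | intermediate
23 | ynal (key-step precursor) | O=C[C@H](CC(=O)OC(C)(C)C)[C@H](O[Si](C)(C)C(C)(C)C)C/C(COCc1ccc(OC)cc1)=C\[C@@H](O[Si](CC)(CC)CC)CC#C | intermediate
24 | dimethylzinc | C[Zn]C | starting material
25 | macrocyclic dienol (key-step product) | O[C@@H]1/C=C(C)/C[C@H](O[Si](CC)(CC)CC)/C=C(COCc2ccc(OC)cc2)\C[C@@H](O[Si](C)(C)C(C)(C)C)[C@H]1CC(=O)OC(C)(C)C | intermediate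
26 | C6 trimethylsilyl ether, C12 trimethylsilyl ester | C[Si](C)(C)O[C@@H]1/C=C(C)/C[C@H](O[Si](CC)(CC)CC)/C=C(COCc2ccc(OC)cc2)\C[C@@H](O[Si](C)(C)C(C)(C)C)[C@H]1CC(=O)O[Si](C)(C)C | intermediate
27 | hydroxy acid | O[C@@H]1/C=C(C)/C[C@H](O[Si](CC)(CC)CC)/C=C(COCc2ccc(OC)cc2)\C[C@@H](O[Si](C)(C)C(C)(C)C)[C@H]1CC(=O)O | intermediate
28 | trans-fused γ-lactone | O=C1C[C@H]2[C@H](O1)/C=C(C)/C[C@H](O[Si](CC)(CC)CC)/C=C(COCc1ccc(OC)cc1)\C[C@H]2O[Si](C)(C)C(C)(C)C | intermediate
29 | lithium enolate of 28 | [Li+].[O-]C1=C[C@H]2[C@H](O1)/C=C(C)/C[C@H](O[Si](CC)(CC)CC)/C=C(COCc1ccc(OC)cc1)\C[C@H]2O[Si](C)(C)C(C)(C)C | intermediate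
30 | C11 dimethylaminomethyl lactone | O=C1C(CN(C)C)[C@H]2[C@H](O1)/C=C(C)/C[C@H](O[Si](CC)(CC)CC)/C=C(COCc1ccc(OC)cc1)\C[C@H]2O[Si](C)(C)C(C)(C)C | intermediate
31 | trimethylammonium iodide of 30 | [I-].O=C1C(C[N+](C)(C)C)[C@H]2[C@H](O1)/C=C(C)/C[C@H](O[Si](CC)(CC)CC)/C=C(COCc1ccc(OC)cc1)\C[C@H]2O[Si](C)(C)C(C)(C)C | intermediate
32 | α-methylene lactone (2-OTES, 8-OTBS, 14-OPMB) | O=C1C(=C)[C@H]2[C@H](O1)/C=C(C)/C[C@H](O[Si](CC)(CC)CC)/C=C(COCc1ccc(OC)cc1)\C[C@H]2O[Si](C)(C)C(C)(C)C | intermediate
33 | C2 alcohol | O=C1C(=C)[C@H]2[C@H](O1)/C=C(C)/C[C@H](O)/C=C(COCc1ccc(OC)cc1)\C[C@H]2O[Si](C)(C)C(C)(C)C | intermediate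
34 | C2 acetate | O=C1C(=C)[C@H]2[C@H](O1)/C=C(C)/C[C@H](OC(C)=O)/C=C(COCc1ccc(OC)cc1)\C[C@H]2O[Si](C)(C)C(C)(C)C | intermediate
35 | C8 alcohol | O=C1C(=C)[C@H]2[C@H](O1)/C=C(C)/C[C@H](OC(C)=O)/C=C(COCc1ccc(OC)cc1)\C[C@H]2O | intermediate
36 | C8 methacrylate, PMB ether | O=C1C(=C)[C@H]2[C@H](O1)/C=C(C)/C[C@H](OC(C)=O)/C=C(COCc1ccc(OC)cc1)\C[C@H]2OC(=O)C(C)=C | intermediate
37 | CNP0138477.2 | C=C(C)C(=O)O[C@@H]1C/C(CO)=C\[C@@H](OC(C)=O)C/C(C)=C/[C@H]2OC(=O)C(=C)[C@@H]21 | target

**Step count and risks**

Total step count: 24. Longest linear sequence: 21 steps (steps 1–3, then 7–24; equally steps 4–6, then 7–24).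

Steps most likely to fail:

1. Step 15 (Proposed new method). Intermolecular alkyne–aldehyde coupling (oligomerisation) or plain methyl transfer to the aldehyde may outrun the strained ten-membered closure, or C–C bond formation may occur at C4 (exo mode). The fallback uses known chemistry, sets out from 21 and comes back at 25. Negishi carboalumination of the terminal alkyne of 21 (Me3Al, Cp2ZrCl2 cat., CH2Cl2; then I2) should give the (E)-2-methyl-1-iodoalkene ester F1, with the C15 methyl and the C4=C5 geometry already in place. LiBH4 reduction of the methyl ester would give the primary alcohol F2, and Dess–Martin oxidation the iodo aldehyde F3. Intramolecular Nozaki–Hiyama–Kishi reaction of F3 (CrCl2, NiCl2 cat., DMSO/THF, high dilution) forms the same C5–C6 bond with retention of alkene geometry and returns to the route at 25; C6 epimers would be separated if facial selectivity is incomplete.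

2. Step 7. Deprotonation of 12 at C7 by the organomagnesium reagent, with β-elimination opening of the epoxide, or addition to the ester groups, may compete with SN2 opening at C9. The fallback sets out from 6 and 5 and comes back at 15; it moves the alkylation behind the coupling. Hydroxyl-directed borane reduction of 6 (as in step 5) gives methyl (3S)-3,4-dihydroxybutanoate F4. Tosylation and ring closure as in step 6 give methyl 2-[(2S)-oxiran-2-yl]acetate F5, a simple β,γ-epoxy ester of a class known to be opened at the terminus by copper-catalysed Grignard reagents. Opening with 14 gives the unbranched β-hydroxy ester F6, and Fráter–Seebach alkylation of its dianion (LiN(iPr)2, 2.1 equiv; then 7) installs the C11–C12 arm anti to O8 and returns to 15.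

3. Step 16. The Lewis acidic silyl triflate may ionise the allylic C6–O bond or strip the TES ether before the tert-butyl ester is dealkylated. The fallback sets out from 25 and comes back at 28, replacing steps 16 and 17 (no new compound, F0). It is a direct alkoxide lactonisation: the C6 hydroxyl is deprotonated with LiN(SiMe3)2 (THF, −78 → 0 °C) and the lithium alkoxide displaces tert-butoxide from the ester in a 5-exo-trig acyl substitution. The lithium counter-ion and low temperature are chosen to hold back 1,3-migration of the TBS group from O8 to O6.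

Further compounds
F1 | step 15 | (E)-alkenyl iodide ester: 21 with the terminal alkyne replaced by C(CH3)=CHI, C3 and I trans | COC(=O)[C@H](CC(=O)OC(C)(C)C)[C@H](O[Si](C)(C)C(C)(C)C)C/C(COCc1ccc(OC)cc1)=C\[C@@H](O[Si](CC)(CC)CC)C/C(C)=C/I
F2 | step 15 | C6 primary alcohol of F1 | OC[C@H](CC(=O)OC(C)(C)C)[C@H](O[Si](C)(C)C(C)(C)C)C/C(COCc1ccc(OC)cc1)=C\[C@@H](O[Si](CC)(CC)CC)C/C(C)=C/I
F3 | step 15 | C6 aldehyde with (E)-alkenyl iodide | O=C[C@H](CC(=O)OC(C)(C)C)[C@H](O[Si](C)(C)C(C)(C)C)C/C(COCc1ccc(OC)cc1)=C\[C@@H](O[Si](CC)(CC)CC)C/C(C)=C/I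
F4 | step 7 | methyl (3S)-3,4-dihydroxybutanoate | COC(=O)C[C@H](O)CO
F5 | step 7 | methyl 2-[(2S)-oxiran-2-yl]acetate | COC(=O)C[C@H]1CO1
F6 | step 7 | methyl (3R,5E)-3-hydroxy-5-{[(4-methoxybenzyl)oxy]methyl}-7-(oxan-2-yloxy)hept-5-enoate | COC(=O)C[C@H](O)C/C(COCc1ccc(OC)cc1)=C\COC1CCCCO1
F0 | step 16 | none | none
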